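The ratio I began with was left-handed product made per solid reagent charged, read where the south and south-west curves level off. The south run levelled at a mean of 11.5% of the substrates charged, which is 0.575 per solid reagent. The last south-west reading gives 0.675. So I took the solid's share, the left-handed product finally made per solid reagent charged, as the reading 0.625. This treats solid reagent as the limiting reagent, and in the flask it is charged below either substrate. My reckoning for the flask was therefore 25.0%, provided its charge had been consumed by 3.0 d.

Would it be? The east run reached 30% at 2.50 d, and at that share this is a mean use of 0.461 M d⁻¹, which by that time adds up to less solid reagent than the east run was charged with. Replacing the curve by this mean, the flask's 0.960 M takes 2.08 d. The same mean ends the south charge at 1.04 d, yet its plateau appeared at the 1.67 d reading, which allows a lag of 0.628 d. Together these make 2.71 d, which is shorter than the time asked. So I expected the flask on its plateau, with c(partner) low, though these runs did not size it.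

| setting | south | east | south-west | flask |
|---|---|---|---|---|
| left-handed substrate | 1.2 M | 1.2 M | 1.8 M | 1.2 M |
| right-handed substrate | 1.2 M | 1.2 M | 1.8 M | 1.2 M |
| solid reagent | 0.48 M | 1.9 M | 0.96 M | 0.960 M |
| catalyst | 6 mM | 6 mM | 6 mM | 6.0 mM |
| remark | run made earlier | run made earlier | run made earlier |  |
| time |  |  |  | 3.0 d |

| run | time / d | left-handed product / % | left-handed substrate / % |
|---|---|---|---|
| south | 0.333 | 3 | 49 |
| south | 0.833 | 10 | 42 |
| south | 1.67 | 12 | 37 |
| south | 2.50 | 11 | 39 |
| east | 0.333 | 2 | 48 |
| east | 0.833 | 9 | 44 |
| east | 1.67 | 22 | 31 |
| east | 2.50 | 30 | 17 |
| south-west | 0.625 | 6 | 46 |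
| south-west | 1.25 | 12 | 40 |
| south-west | 1.67 | 16 | 34 |
| south-west | 2.50 | 18 | 33 |

(each reading ± 1.5 percentage points)

- the left-handed product standing at 3.0 d, as a percentage of the left-handed substrate and right-handed substrate together charged
- concentration of partner in solution at 3.0 d, in percent of saturation

- catalyst is single-handed; left-handed substrate and right-handed substrate are mirror images of each other, charged as a racemate, each of them at the stated concentration
- given per volume of solution although it is solid: solid reagent
- the analysis behind the earlier runs scatters by 1.5 percentage points, standard deviation
- at the start none of the solid reagent is in solution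
- partner is what solid reagent becomes in solution

The forecast gave 21% and 50%, “leaving the flask near equilibrium at 3 d”. Its product stands below mine, and it keeps partner in solution.

The flask gave 25.4% and 1.16%.

    partner + catalyst + left-handed substrate → catalyst + left-handed product (k = 16.0 L² mol⁻² h⁻¹)
    partner + catalyst + right-handed substrate → catalyst + right-handed product (k = 7.40 L² mol⁻² h⁻¹)
    solid reagent ⇌ partner, rate k3*(cs3 - [partner]) while solid is left; crystals form when [partner] > cs3 (solubility = 0.920 M, k = 0.0280 h⁻¹)
    partner → decomposition product (k = 2.90 × 10⁻⁴ h⁻¹)

At 3.00 d the flask held 0% of its solid reagent and c(partner) of 0.0107 M, and on c(partner) it parts from the forecast. Its share came to 0.636, beside my 0.625. For the neighbour flask with 0.24 M of solid reagent, the share 0.625 gives 6.25%; the computed neighbour gave 6.74%.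

The data were generated by integration from invented constants, noise included.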